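**Retrosynthetic overview**
- The ring–chain bond C3–C1′ is made last, by Friedel–Crafts allylation of menadiol with the complete C40 allylic alcohol, followed by oxidation to the quinone.
- The C40 chain is cut at C12′–C13′ (allyl–allyl): a C25 allyl sulfone is alkylated with 12-bromofarnesyl acetate, then desulfonylated with Pd/hydride.
- The C25 unit is cut at C24′–C25′ (alkyl–allyl): Cu-catalysed coupling of (S)-citronellylmagnesium bromide with the same 12-bromofarnesyl acetate, which is made once from farnesyl acetate and used twice.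
- The only stereocentre (C27′, R) comes from geranial by an organocatalytic iminium transfer hydrogenation to (S)-citronellal; the descriptor changes from S to R later only because the CIP priorities change.
- No ring is formed in the route; the naphthalene ring system is bought as menadiol and attached in the last step.

Assumption: geranial (the pure E isomer of citral) and menadiol are bought as such and used under argon.

**Step 1**
Reactants: 1 geranial
Product: 3 (S)-citronellol, via (S)-citronellal 2 (not isolated)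
Conditions: morpholinium salt of a confined BINOL-derived imidodiphosphate anion with 3,3′-(2,4,6-triethylphenyl) groups (5 mol%), Hantzsch ester (1.1 equiv), dioxane, 50 °C; then NaBH4, MeOH, 0 °C
Reagents that add atoms: none
Why: Proposed new method: counteranion-directed iminium transfer hydrogenation with a new catalyst, in which achiral morpholine forms the (E)-iminium ion of 1 and the narrow pocket of the chiral imidodiphosphate anion ion-pairs with it and hydrogen-bonds the N–H of the Hantzsch ester, so that hydride reaches only the Re face of C3 and sets 3S (the anion enantiomer that does this is fixed in a first run, its mirror image gives 3R), the tighter pocket being expected to tell the β-methyl from the β-CH2 chain better than an open phosphate; the closest known reaction is the transfer hydrogenation of citral with a morpholinium 3,3′-diaryl-BINOL phosphate and a Hantzsch ester (about 90% ee), and NaBH4 reduces the aldehyde in the same flask before it can cyclise.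

**Step 2**
Reactants: 3 (S)-citronellol
Product: 4 (S)-citronellyl bromide
Conditions: CBr4, PPh3, CH2Cl2, 0 °C
Reagents that add atoms: carbon tetrabromide, BrC(Br)(Br)Br
Why: Appel reaction, an SN2 displacement at the primary carbon two bonds from the stereocentre, which is not touched.

**Step 3**
Reactants: 5 (2E,6E)-farnesyl acetate
Product: 6 (2E,6E,10E)-12-hydroxy-3,7,11-trimethyldodeca-2,6,10-trien-1-yl acetate
Conditions: SeO2 (0.1 equiv), salicylic acid (0.1 equiv), t-BuOOH (3 equiv), CH2Cl2, rt
Reagents that add atoms: tert-butyl hydroperoxide, CC(C)(C)OO; selenium dioxide (catalytic oxygen carrier), O=[Se]=O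
Why: Catalytic SeO2/t-BuOOH allylic oxidation (ene reaction, then [2,3]-sigmatropic shift) attacks the most electron-rich terminal double bond, farthest from the acetate, and hydroxylates the methyl trans to the chain, giving the 10E allylic alcohol.

**Step 4**
Reactants: 6 (2E,6E,10E)-12-hydroxy-3,7,11-trimethyldodeca-2,6,10-trien-1-yl acetate
Product: 7 (2E,6E,10E)-12-bromo-3,7,11-trimethyldodeca-2,6,10-trien-1-yl acetate
Conditions: CBr4, PPh3, CH2Cl2, −20 → 0 °C
Reagents that add atoms: carbon tetrabromide, BrC(Br)(Br)Br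
Why: Appel reaction on the primary allylic alcohol (SN2, no allylic shift), with the double-bond geometry and the acetate left intact.

**Step 5**
Reactants: 4 (S)-citronellyl bromide; 7 (2E,6E,10E)-12-bromo-3,7,11-trimethyldodeca-2,6,10-trien-1-yl acetate
Product: 10 (2E,6E,10E,15R)-3,7,11,15,19-pentamethylicosa-2,6,10,18-tetraen-1-ol, via citronellyl Grignard 8 (not isolated), via C25 acetate 9 (not isolated)
Conditions: Mg, THF, 40 °C; then 7, Li2CuCl4 (3 mol%), THF, −78 → −10 °C; then K2CO3, MeOH, rt
Reagents that add atoms: none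
Why: Copper-catalysed Grignard–allylic bromide cross-coupling substitutes the bromide at its primary carbon (SN2, 10E kept) much faster than the Grignard reagent touches the acetate at −78 °C, and methanolysis then frees the alcohol; the stereocentre is remote and unchanged (now 15R by priority change only).

**Step 6**
Reactants: 10 (2E,6E,10E,15R)-3,7,11,15,19-pentamethylicosa-2,6,10,18-tetraen-1-ol
Product: 12 [(2E,6E,10E,15R)-3,7,11,15,19-pentamethylicosa-2,6,10,18-tetraen-1-yl] phenyl sulfone, via C25 bromide 11 (not isolated)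
Conditions: PBr3 (0.4 equiv), Et2O, −10 °C; then PhSO2Na, DMF, rt
Reagents that add atoms: sodium benzenesulfinate, [Na+].[O-]S(=O)c1ccccc1
Why: Bromination of the primary allylic alcohol and S-alkylation of the sulfinate are both SN2 at C1, so the 2E bond stays and the thermodynamically preferred primary allyl sulfone results.

**Step 7**
Reactants: 12 [(2E,6E,10E,15R)-3,7,11,15,19-pentamethylicosa-2,6,10,18-tetraen-1-yl] phenyl sulfone; 7 (2E,6E,10E)-12-bromo-3,7,11-trimethyldodeca-2,6,10-trien-1-yl acetate
Product: 14 (2E,6E,10E,14E,18E,22E,27R)-3,7,11,15,19,23,27,31-octamethyl-13-(phenylsulfonyl)dotriaconta-2,6,10,14,18,22,30-heptaen-1-yl acetate, via lithiated C25 sulfone 13 (not isolated)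
Conditions: n-BuLi (1.05 equiv), THF/DMPU, −78 °C; then 7, −78 → −40 °C
Reagents that add atoms: none
Why: Biellmann-type (Julia) sulfone alkylation: the sulfone-stabilised allyl anion is alkylated at its α-carbon by the primary allylic bromide (SN2, faster than attack on the acetate at −78 °C), joining the halves head-to-tail with all double bonds in place; the new C13 centre is a mixture that is removed in step 8.

**Step 8**
Reactants: 14 (2E,6E,10E,14E,18E,22E,27R)-3,7,11,15,19,23,27,31-octamethyl-13-(phenylsulfonyl)dotriaconta-2,6,10,14,18,22,30-heptaen-1-yl acetate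
Product: 16 (2E,6E,10E,14E,18E,22E,27R)-3,7,11,15,19,23,27,31-octamethyldotriaconta-2,6,10,14,18,22,30-heptaen-1-ol, via C40 hydroxy sulfone 15 (not isolated)
Conditions: LiBHEt3 (6 equiv), THF, 0 °C; then PdCl2(dppp) (5 mol%), 0 °C → rt
Reagents that add atoms: none
Why: Hydride first cleaves the acetate to the alkoxide, then Pd-catalysed reductive desulfonylation ionises the allylic sulfone to a π-allyl complex that takes hydride at its less substituted end (C13), so the 14E double bond keeps its place and geometry.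

**Step 9**
Reactants: 16 (2E,6E,10E,14E,18E,22E,27R)-3,7,11,15,19,23,27,31-octamethyldotriaconta-2,6,10,14,18,22,30-heptaen-1-ol; 17 menadiol
Product: 19 2-methyl-3-[(2E,6E,10E,14E,18E,22E,27R)-3,7,11,15,19,23,27,31-octamethyldotriaconta-2,6,10,14,18,22,30-heptaen-1-yl]naphthalene-1,4-dione (target), via C40 hydroquinone 18 (not isolated)
Conditions: 17 (3 equiv), BF3·OEt2, dioxane, 50 °C, Ar; then Ag2O, Et2O, rt
Reagents that add atoms: none
Why: Friedel–Crafts allylation of the electron-rich hydroquinone at C3, its only free position, by the BF3-activated primary allylic alcohol (attack at C1′, 2′E kept to about 9:1), then Ag2O oxidation to the quinone; the minor 2′Z isomer is removed by chromatography on AgNO3-silica or preparative HPLC.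

**Compound list**
1 | geranial, (2E)-3,7-dimethylocta-2,6-dienal | CC(C)=CCC/C(C)=C/C=O | starting material
2 | (S)-citronellal, (3S)-3,7-dimethyloct-6-enal | CC(C)=CCC[C@H](C)CC=O | intermediate
3 | (S)-citronellol, (3S)-3,7-dimethyloct-6-en-1-ol | CC(C)=CCC[C@H](C)CCO | intermediate
4 | (S)-citronellyl bromide, (6S)-8-bromo-2,6-dimethyloct-2-ene | CC(C)=CCC[C@H](C)CCBr | intermediate
5 | (2E,6E)-farnesyl acetate | CC(C)=CCC/C(C)=C/CC/C(C)=C/COC(C)=O | starting material
6 | (2E,6E,10E)-12-hydroxy-3,7,11-trimethyldodeca-2,6,10-trien-1-yl acetate | OC/C(C)=C/CC/C(C)=C/CC/C(C)=C/COC(C)=O | intermediate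
7 | (2E,6E,10E)-12-bromo-3,7,11-trimethyldodeca-2,6,10-trien-1-yl acetate | BrC/C(C)=C/CC/C(C)=C/CC/C(C)=C/COC(C)=O | intermediate
8 | (S)-citronellylmagnesium bromide | CC(C)=CCC[C@H](C)CC[Mg]Br | intermediate
9 | (2E,6E,10E,15R)-3,7,11,15,19-pentamethylicosa-2,6,10,18-tetraen-1-yl acetate | CC(C)=CCC[C@H](C)CCC/C(C)=C/CC/C(C)=C/CC/C(C)=C/COC(C)=O | intermediate
10 | (2E,6E,10E,15R)-3,7,11,15,19-pentamethylicosa-2,6,10,18-tetraen-1-ol | CC(C)=CCC[C@H](C)CCC/C(C)=C/CC/C(C)=C/CC/C(C)=C/CO | intermediate
11 | (2E,6E,10E,15R)-1-bromo-3,7,11,15,19-pentamethylicosa-2,6,10,18-tetraene | CC(C)=CCC[C@H](C)CCC/C(C)=C/CC/C(C)=C/CC/C(C)=C/CBr | intermediate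
12 | [(2E,6E,10E,15R)-3,7,11,15,19-pentamethylicosa-2,6,10,18-tetraen-1-yl] phenyl sulfone | CC(C)=CCC[C@H](C)CCC/C(C)=C/CC/C(C)=C/CC/C(C)=C/CS(=O)(=O)c1ccccc1 | intermediate
13 | [(2E,6E,10E,15R)-3,7,11,15,19-pentamethyl-1-(phenylsulfonyl)icosa-2,6,10,18-tetraen-1-yl]lithium | CC(C)=CCC[C@H](C)CCC/C(C)=C/CC/C(C)=C/CC/C(C)=C/C([Li])S(=O)(=O)c1ccccc1 | intermediate
14 | (2E,6E,10E,14E,18E,22E,27R)-3,7,11,15,19,23,27,31-octamethyl-13-(phenylsulfonyl)dotriaconta-2,6,10,14,18,22,30-heptaen-1-yl acetate (C13 epimers) | CC(C)=CCC[C@H](C)CCC/C(C)=C/CC/C(C)=C/CC/C(C)=C/C(S(=O)(=O)c1ccccc1)C/C(C)=C/CC/C(C)=C/CC/C(C)=C/COC(C)=O | intermediate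
15 | (2E,6E,10E,14E,18E,22E,27R)-3,7,11,15,19,23,27,31-octamethyl-13-(phenylsulfonyl)dotriaconta-2,6,10,14,18,22,30-heptaen-1-ol (C13 epimers, present as lithium alkoxide) | CC(C)=CCC[C@H](C)CCC/C(C)=C/CC/C(C)=C/CC/C(C)=C/C(S(=O)(=O)c1ccccc1)C/C(C)=C/CC/C(C)=C/CC/C(C)=C/CO | intermediate
16 | (2E,6E,10E,14E,18E,22E,27R)-3,7,11,15,19,23,27,31-octamethyldotriaconta-2,6,10,14,18,22,30-heptaen-1-ol | CC(C)=CCC[C@H](C)CCC/C(C)=C/CC/C(C)=C/CC/C(C)=C/CC/C(C)=C/CC/C(C)=C/CC/C(C)=C/CO | intermediate
17 | menadiol, 2-methylnaphthalene-1,4-diol | Cc1cc(O)c2ccccc2c1O | starting material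
18 | 2-methyl-3-[(2E,6E,10E,14E,18E,22E,27R)-3,7,11,15,19,23,27,31-octamethyldotriaconta-2,6,10,14,18,22,30-heptaen-1-yl]naphthalene-1,4-diol | CC(C)=CCC[C@H](C)CCC/C(C)=C/CC/C(C)=C/CC/C(C)=C/CC/C(C)=C/CC/C(C)=C/CC/C(C)=C/Cc1c(C)c(O)c2ccccc2c1O | intermediate
19 | 2-methyl-3-[(2E,6E,10E,14E,18E,22E,27R)-3,7,11,15,19,23,27,31-octamethyldotriaconta-2,6,10,14,18,22,30-heptaen-1-yl]naphthalene-1,4-dione | CC(C)=CCC[C@H](C)CCC/C(C)=C/CC/C(C)=C/CC/C(C)=C/CC/C(C)=C/CC/C(C)=C/CC/C(C)=C/CC1=C(C)C(=O)c2ccccc2C1=O | target

**Step count**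
Total: 9 steps. Longest linear sequence: 7 steps (steps 1, 2, 5, 6, 7, 8, 9; the branch through steps 3 and 4 is equally long).

**Steps most likely to fail, with fallbacks**

Step 1 (the proposed new catalyst; turnover or ee may fall short of what a single enantiomer needs). The fallback replaces organocatalysis by known biocatalysis and sets out from 1. An (S)-selective ene-reductase of the Old Yellow Enzyme family, with NADPH recycled by glucose dehydrogenase and glucose in phosphate buffer at 30 °C, reduces the C2=C3 bond to (S)-citronellal 2; enzymes of this class are reported to give it in over 95% ee. The route is rejoined at 2, which NaBH4 takes on to 3 as in step 1; no compound outside the list is made (F0).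

Step 5 (SN2′ attack or loss of the acetate would spoil the alkyl–allyl coupling). The fallback replaces the organometallic coupling by a sulfone alkylation and sets out from 4 and 7. Bromide 4 and PhSO2Na in DMF give (S)-citronellyl phenyl sulfone F1. Its α-lithio derivative (n-BuLi, THF, −78 °C) is alkylated by 7 to the C25 sulfonyl acetate F2, with the sulfone on C13 as a mixture of epimers. Sodium amalgam with Na2HPO4 in MeOH, followed by K2CO3 in MeOH, removes the sulfonyl group and the acetate, and the route is rejoined at 10.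

Step 9 (modest yield and partial loss of the 2′E geometry in the cationic allylation). The fallback replaces the Friedel–Crafts reaction by a geometry-retaining aryl–allyl coupling and sets out from 16. PBr3 in Et2O at −10 °C gives the C40 allylic bromide F3. Bought 2-bromo-1,4-dimethoxy-3-methylnaphthalene is lithiated (n-BuLi, THF, −78 °C), converted to the aryl cuprate with CuBr·SMe2 and alkylated by F3 at the primary carbon, which gives the hydroquinone dimethyl ether F4. Ceric ammonium nitrate in MeCN/H2O at 0 °C then demethylates it oxidatively, and the route is rejoined at the target 19.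

**Further compounds**
F0 | step 1 | none | none
F1 | step 5 | (S)-citronellyl phenyl sulfone, [(3S)-3,7-dimethyloct-6-en-1-yl]sulfonylbenzene | CC(C)=CCC[C@H](C)CCS(=O)(=O)c1ccccc1
F2 | step 5 | (2E,6E,10E,15S)-3,7,11,15,19-pentamethyl-13-(phenylsulfonyl)icosa-2,6,10,18-tetraen-1-yl acetate (C13 epimers; same spatial arrangement at C15 as in 10) | CC(C)=CCC[C@H](C)CC(S(=O)(=O)c1ccccc1)C/C(C)=C/CC/C(C)=C/CC/C(C)=C/COC(C)=O
F3 | step 9 | (2E,6E,10E,14E,18E,22E,27R)-1-bromo-3,7,11,15,19,23,27,31-octamethyldotriaconta-2,6,10,14,18,22,30-heptaene | CC(C)=CCC[C@H](C)CCC/C(C)=C/CC/C(C)=C/CC/C(C)=C/CC/C(C)=C/CC/C(C)=C/CC/C(C)=C/CBr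
F4 | step 9 | 1,4-dimethoxy-2-methyl-3-[(2E,6E,10E,14E,18E,22E,27R)-3,7,11,15,19,23,27,31-octamethyldotriaconta-2,6,10,14,18,22,30-heptaen-1-yl]naphthalene | CC(C)=CCC[C@H](C)CCC/C(C)=C/CC/C(C)=C/CC/C(C)=C/CC/C(C)=C/CC/C(C)=C/CC/C(C)=C/Cc1c(C)c(OC)c2ccccc2c1OC
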